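**Retrosynthetic overview**

1. The last step only unmasks six phenols (allyl ethers); every C–C bond and all three stereocentres are in place after the key step.
2. Key disconnection: bonds C1–C2 and C5–C6 of cyclohexene ring C (C1 = CH–C(=O), C2 = CH–benzofuranyl, C3=C4(CH3), C5 = CH2, C6 = CH–aryl), made in one enantioselective exo Diels–Alder reaction between a flat 2'-hydroxychalcone (rings A and B) and a flat (E)-1-aryl-3-methylbutadiene (rings D, E, F).
3. Enabling feature: the free phenol of ring A is ortho to the C1 ketone, so O–H and C=O clamp one boron atom in a six-membered chelate that activates the enone and carries a chiral biaryl; the C3=C4 double bond lies opposite the C1–C6 bond with CH3 on C4 para to the acyl carbon, so ring C is a regiochemically matched Diels–Alder retron.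
4. Dienophile: C-prenylated resacetophenone (ring A) plus ring B aldehyde by Claisen–Schmidt condensation. Diene: iodoresorcinol aldehyde plus aryl alkyne by Sonogashira coupling/cyclisation, then two Wittig olefinations.
5. Ring order: furan ring E first, cyclohexene ring C last; rings A, B, D and F are bought as arenes, and 2,4-dihydroxybenzaldehyde supplies both ring B and ring D.

Key step: step 11

Assumption: the sense of induction of the biaryl borate is taken from the shielding model given in step 11 (the (S)-ligand leaves the Si faces of the chelated s-cis enone open); should the induction prove opposite, (R)-VANOL is used in step 11 and nothing else changes.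

**Route**

Step 1
Reactants: 1 2,4-dihydroxybenzaldehyde
Product: 2 2,4-dihydroxy-5-iodobenzaldehyde
Conditions: ICl, AcOH, 25 °C
Reagents that add atoms: iodine monochloride, ClI
Why: Electrophilic aromatic iodination is expected at C5, para to the 2-OH and ortho to the 4-OH, because C3 between the two oxygens is the more hindered site and the formyl group slows a second substitution; the minor 3-iodo isomer is removed by crystallisation.

Step 2
Reactants: 2 2,4-dihydroxy-5-iodobenzaldehyde; 3 1-ethynyl-3,5-dimethoxybenzene
Product: 5 2-(3,5-dimethoxyphenyl)-6-hydroxy-1-benzofuran-5-carbaldehyde, via alkynylphenol 4 (not isolated)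
Conditions: PdCl2(PPh3)2 (cat.), CuI (cat.), Et3N, DMF, 25 → 70 °C
Reagents that add atoms: none
Why: Sonogashira coupling at the C–I bond gives the ortho-alkynylphenol 4, whose 4-OH then adds to the metal-activated alkyne in a 5-endo-dig cycloisomerisation under the same basic conditions (tandem Sonogashira/heteroannulation of ortho-iodophenols), closing furan ring E.

Step 3
Reactants: 5 2-(3,5-dimethoxyphenyl)-6-hydroxy-1-benzofuran-5-carbaldehyde
Product: 6 2-(3,5-dihydroxyphenyl)-6-hydroxy-1-benzofuran-5-carbaldehyde
Conditions: BBr3, CH2Cl2, −78 → 25 °C; then H2O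
Reagents that add atoms: none
Why: Boron tribromide cleaves aryl methyl ethers by O-complexation and SN2 attack of bromide on the methyl group, a standard unmasking of 2-arylbenzofuran resorcinols that should leave the chelated formyl group intact at low temperature.

Step 4
Reactants: 6 2-(3,5-dihydroxyphenyl)-6-hydroxy-1-benzofuran-5-carbaldehyde
Product: 7 2-[3,5-bis(allyloxy)phenyl]-6-(allyloxy)-1-benzofuran-5-carbaldehyde
Conditions: allyl bromide, K2CO3, DMF, 50 °C
Reagents that add atoms: allyl bromide, C=CCBr
Why: Williamson etherification of all three phenoxides (the formyl-chelated 6-OH included, in DMF with gentle heating) installs allyl ethers that tolerate ylides, base and the borate Lewis acid and can be removed at the end under neutral conditions.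

Step 5
Reactants: 7 2-[3,5-bis(allyloxy)phenyl]-6-(allyloxy)-1-benzofuran-5-carbaldehyde
Product: 8 (E)-4-{2-[3,5-bis(allyloxy)phenyl]-6-(allyloxy)-1-benzofuran-5-yl}but-3-en-2-one
Conditions: Ph3P=CHC(O)CH3, toluene, 90 °C
Reagents that add atoms: 1-(triphenylphosphoranylidene)propan-2-one, CC(=O)C=P(c1ccccc1)(c1ccccc1)c1ccccc1
Why: Wittig olefination with a carbonyl-stabilised ylide is E-selective and should give the (E)-enone cleanly, without the double condensation that acetone itself could undergo.

Step 6
Reactants: 8 (E)-4-{2-[3,5-bis(allyloxy)phenyl]-6-(allyloxy)-1-benzofuran-5-yl}but-3-en-2-one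
Product: 9 2-[3,5-bis(allyloxy)phenyl]-6-(allyloxy)-5-[(1E)-3-methylbuta-1,3-dien-1-yl]-1-benzofuran
Conditions: Ph3PCH3Br, KOtBu, THF, 0 → 25 °C
Reagents that add atoms: methyltriphenylphosphonium bromide, C[P+](c1ccccc1)(c1ccccc1)c1ccccc1.[Br-]
Why: Wittig methylenation of the methyl ketone with the non-stabilised ylide converts C=O into C=CH2 without touching the existing E-alkene, giving the (E)-1-aryl-3-methylbuta-1,3-diene, which is kept cold and used promptly.

Step 7
Reactants: 10 1-(2,4-dihydroxyphenyl)ethanone
Product: 11 1-[2,4-dihydroxy-3-(3-methylbut-2-en-1-yl)phenyl]ethanone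
Conditions: prenyl bromide, KOH (10% aq.), 0 → 25 °C
Reagents that add atoms: prenyl bromide (1-bromo-3-methylbut-2-ene), CC(C)=CCBr
Why: In water the ambident resorcinolate is C-alkylated preferentially at C3, the carbon flanked by both oxygens, by SN2 reaction with prenyl bromide (direct C-prenylation of resacetophenone); O-prenyl and 5-prenyl isomers are removed by chromatography.

Step 8
Reactants: 11 1-[2,4-dihydroxy-3-(3-methylbut-2-en-1-yl)phenyl]ethanone
Product: 12 1-[4-(allyloxy)-2-hydroxy-3-(3-methylbut-2-en-1-yl)phenyl]ethanone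
Conditions: allyl bromide (1.1 equiv), K2CO3, acetone, reflux
Reagents that add atoms: allyl bromide, C=CCBr
Why: Williamson etherification is selective for the 4-OH because the 2-OH is held in a hydrogen bond to the acetyl group and is much less nucleophilic.

Step 9
Reactants: 1 2,4-dihydroxybenzaldehyde
Product: 13 2,4-bis(allyloxy)benzaldehyde
Conditions: allyl bromide, K2CO3, DMF, 50 °C
Reagents that add atoms: allyl bromide, C=CCBr
Why: Double Williamson etherification under standard conditions protects both phenols of the ring B aldehyde.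

Step 10
Reactants: 12 1-[4-(allyloxy)-2-hydroxy-3-(3-methylbut-2-en-1-yl)phenyl]ethanone; 13 2,4-bis(allyloxy)benzaldehyde
Product: 14 (E)-1-[4-(allyloxy)-2-hydroxy-3-(3-methylbut-2-en-1-yl)phenyl]-3-[2,4-bis(allyloxy)phenyl]prop-2-en-1-one
Conditions: KOH (50% aq.), EtOH, 25 °C; then dilute HCl
Reagents that add atoms: none
Why: Claisen–Schmidt condensation of the acetophenone enolate with the non-enolisable aldehyde followed by E1cB dehydration gives the thermodynamically favoured (E)-chalcone, with the 2'-OH left free for the key step.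

Step 11
Reactants: 14 (E)-1-[4-(allyloxy)-2-hydroxy-3-(3-methylbut-2-en-1-yl)phenyl]-3-[2,4-bis(allyloxy)phenyl]prop-2-en-1-one; 9 2-[3,5-bis(allyloxy)phenyl]-6-(allyloxy)-5-[(1E)-3-methylbuta-1,3-dien-1-yl]-1-benzofuran
Product: 17 [(1R,2R,6S)-2-{2-[3,5-bis(allyloxy)phenyl]-6-(allyloxy)-1-benzofuran-5-yl}-6-[2,4-bis(allyloxy)phenyl]-4-methylcyclohex-3-en-1-yl][4-(allyloxy)-2-hydroxy-3-(3-methylbut-2-en-1-yl)phenyl]methanone, via chalcone spiro-borate 15 (not isolated), via cycloadduct borate 16 (not isolated)
Conditions: (S)-VANOL ((S)-3,3'-diphenyl-2,2'-bi-1-naphthol, 1.2 equiv), B(OPh)3 (1.2 equiv), toluene, 80 °C, then vacuum; 14, 4 Å molecular sieves, PhCF3, 25 °C; then 9 (1.5 equiv), 25 → 40 °C; aqueous NaHCO3 work-up, SiO2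
Reagents that add atoms: none
Why: Exchange of the phenoxide ligand of the in-situ biaryl borate for the ring A phenol of 14 gives the four-coordinate spiro-borate 15, in which phenoxide and ketone oxygen hold boron in a six-membered chelate that locks the enone s-cis and lowers its LUMO; diene 9 then adds in a concerted, asynchronous, normal-electron-demand [4+2] cycloaddition to give borate 16, which is hydrolysed on work-up to 17 with release of the biaryl diol. The closest known reaction type is the chiral biaryl-borate-promoted asymmetric Diels–Alder reaction of 2'-hydroxychalcones (and of peri-hydroxyquinones) with 1-aryl-3-methylbuta-1,3-dienes, a reaction type established for chalcone–dehydroprenylarene pairs of this kind. Ring C is closed by an intermolecular [4π+2π] cycloaddition, suprafacial on both components, that forms C1–C2 and C5–C6 at once. The C1/C6 trans relation is inherited from the E-geometry of the chalcone, the C1/C2 trans relation comes from the exo placement of the acyl-borate relative to the E-diene, and the absolute sense (1R,2R,6S) comes from the (S)-biaryl, whose vaulted naphthol wing on the ketone side covers the Re faces of the α- and β-carbons so that the diene bonds to their Si faces. The step needs regio-, exo- and face-selectivity: regiochemistry is secured because the 1-aryl and 3-methyl groups both place the largest HOMO coefficient on the CH2 terminus, which bonds to the β-carbon of the chelated enone, and exo selectivity is expected because the bulky four-coordinate borate on the carbonyl oxygen is too large to lie under the diene while ring B can stack there; the endo (2S) diastereomer is the expected by-product and is removed by chromatography. Only the boron-chelated enone is activated, so the isolated prenyl and allyl alkenes of both partners should not compete as dienophiles.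

Step 12
Reactants: 17 [(1R,2R,6S)-2-{2-[3,5-bis(allyloxy)phenyl]-6-(allyloxy)-1-benzofuran-5-yl}-6-[2,4-bis(allyloxy)phenyl]-4-methylcyclohex-3-en-1-yl][4-(allyloxy)-2-hydroxy-3-(3-methylbut-2-en-1-yl)phenyl]methanone
Product: 18 [(1R,2R,6S)-2-[2-(3,5-dihydroxyphenyl)-6-hydroxy-1-benzofuran-5-yl]-6-(2,4-dihydroxyphenyl)-4-methylcyclohex-3-en-1-yl][2,4-dihydroxy-3-(3-methylbut-2-en-1-yl)phenyl]methanone (CNP0150120.1)
Conditions: Pd(PPh3)4 (cat.), morpholine (excess), THF, 25 °C, argon; dilute citric acid work-up
Reagents that add atoms: none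
Why: Zerovalent palladium ionises each aryl allyl ether to a π-allylpalladium phenoxide and morpholine captures the allyl group irreversibly (Tsuji–Trost deallylation), a neutral method that should spare the prenyl group, the ring alkene and the three stereocentres, C1 being already the thermodynamically preferred all-trans epimer.

**Compound list**

1 | 2,4-dihydroxybenzaldehyde | O=Cc1ccc(O)cc1O | starting material
2 | 2,4-dihydroxy-5-iodobenzaldehyde | O=Cc1cc(I)c(O)cc1O | intermediate
3 | 1-ethynyl-3,5-dimethoxybenzene | C#Cc1cc(OC)cc(OC)c1 | starting material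
4 | 5-[(3,5-dimethoxyphenyl)ethynyl]-2,4-dihydroxybenzaldehyde (not isolated) | O=Cc1cc(C#Cc2cc(OC)cc(OC)c2)c(O)cc1O | intermediate
5 | 2-(3,5-dimethoxyphenyl)-6-hydroxy-1-benzofuran-5-carbaldehyde | O=Cc1cc2cc(-c3cc(OC)cc(OC)c3)oc2cc1O | intermediate
6 | 2-(3,5-dihydroxyphenyl)-6-hydroxy-1-benzofuran-5-carbaldehyde | O=Cc1cc2cc(-c3cc(O)cc(O)c3)oc2cc1O | intermediate
7 | 2-[3,5-bis(allyloxy)phenyl]-6-(allyloxy)-1-benzofuran-5-carbaldehyde | O=Cc1cc2cc(-c3cc(OCC=C)cc(OCC=C)c3)oc2cc1OCC=C | intermediate
8 | (E)-4-{2-[3,5-bis(allyloxy)phenyl]-6-(allyloxy)-1-benzofuran-5-yl}but-3-en-2-one | CC(=O)/C=C/c1cc2cc(-c3cc(OCC=C)cc(OCC=C)c3)oc2cc1OCC=C | intermediate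
9 | 2-[3,5-bis(allyloxy)phenyl]-6-(allyloxy)-5-[(1E)-3-methylbuta-1,3-dien-1-yl]-1-benzofuran | C=C(C)/C=C/c1cc2cc(-c3cc(OCC=C)cc(OCC=C)c3)oc2cc1OCC=C | intermediate
10 | 1-(2,4-dihydroxyphenyl)ethanone | CC(=O)c1ccc(O)cc1O | starting material
11 | 1-[2,4-dihydroxy-3-(3-methylbut-2-en-1-yl)phenyl]ethanone | CC(=O)c1ccc(O)c(CC=C(C)C)c1O | intermediate
12 | 1-[4-(allyloxy)-2-hydroxy-3-(3-methylbut-2-en-1-yl)phenyl]ethanone | CC(=O)c1ccc(OCC=C)c(CC=C(C)C)c1O | intermediate
13 | 2,4-bis(allyloxy)benzaldehyde | O=Cc1ccc(OCC=C)cc1OCC=C | intermediate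
14 | (E)-1-[4-(allyloxy)-2-hydroxy-3-(3-methylbut-2-en-1-yl)phenyl]-3-[2,4-bis(allyloxy)phenyl]prop-2-en-1-one | CC(C)=CCc1c(OCC=C)ccc(C(=O)/C=C/c2ccc(OCC=C)cc2OCC=C)c1O | intermediate
15 | spiro-borate of 14: boron bound to the ring A 2-phenoxide, the ketone oxygen and both oxygens of (S)-VANOL (S axis not expressible in SMILES; not isolated) | CC(C)=CCc1c(OCC=C)ccc2c1O[B-]1(Oc3c(c(-c4ccccc4)cc4ccccc34)-c3c(O1)c4ccccc4cc3-c3ccccc3)[O+]=C2/C=C/c1ccc(OCC=C)cc1OCC=C | intermediate
16 | (1R,2R,6S)-cycloadduct still bound to boron as the (S)-VANOL spiro-borate (not isolated) | CC(C)=CCc1c(OCC=C)ccc2c1O[B-]1(Oc3c(c(-c4ccccc4)cc4ccccc34)-c3c(O1)c4ccccc4cc3-c3ccccc3)[O+]=C2[C@@H]1[C@@H](c3ccc(OCC=C)cc3OCC=C)CC(C)=C[C@H]1c1cc3cc(-c4cc(OCC=C)cc(OCC=C)c4)oc3cc1OCC=C | intermediate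
17 | [(1R,2R,6S)-2-{2-[3,5-bis(allyloxy)phenyl]-6-(allyloxy)-1-benzofuran-5-yl}-6-[2,4-bis(allyloxy)phenyl]-4-methylcyclohex-3-en-1-yl][4-(allyloxy)-2-hydroxy-3-(3-methylbut-2-en-1-yl)phenyl]methanone | CC(C)=CCc1c(OCC=C)ccc(C(=O)[C@@H]2[C@@H](c3ccc(OCC=C)cc3OCC=C)CC(C)=C[C@H]2c2cc3cc(-c4cc(OCC=C)cc(OCC=C)c4)oc3cc2OCC=C)c1O | intermediate
18 | [(1R,2R,6S)-2-[2-(3,5-dihydroxyphenyl)-6-hydroxy-1-benzofuran-5-yl]-6-(2,4-dihydroxyphenyl)-4-methylcyclohex-3-en-1-yl][2,4-dihydroxy-3-(3-methylbut-2-en-1-yl)phenyl]methanone | CC(C)=CCc1c(O)ccc(C(=O)[C@@H]2[C@@H](c3ccc(O)cc3O)CC(C)=C[C@H]2c2cc3cc(-c4cc(O)cc(O)c4)oc3cc2O)c1O | target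

**Step count and risks**

Total step count: 12. Longest linear sequence: 8 steps (steps 1 to 6, then 11 and 12).

The three steps most likely to fail:

First, step 11. The acyl-borate may slip under the diene to a comparable extent (poor exo/endo discrimination), facial control by the biaryl may be weaker than or opposite to the model, and the electron-rich diene may oligomerise under the Lewis acid faster than it cycloadds. The fallback sets out from 14 and 9 and comes back to the route at 18. Both fragments are freed of their allyl groups at the fragment stage (Pd(PPh3)4, morpholine, THF, 25 °C), giving morachalcone A F1 and the triol diene F2, which is used at once because an ortho-hydroxyaryl diene cyclises to a chromene with acid. F1 and F2 are then combined in aqueous buffer (Tris-HCl pH 8, a few per cent DMSO, 37 °C) with a recombinant exo-selective flavin-dependent Diels–Alderase from Morus alba (MaDA-3 type). Enzymes of this class accept morachalcone A with dehydroprenyl arenes and deliver the trans,trans adducts in the natural absolute configuration, so 18 should result directly and step 12 is not needed.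

Second, step 7. O-alkylation, attack at C5 and double prenylation compete with C3-alkylation of the resorcinolate. The fallback sets out from 10 and comes back at 11. The 4-OH of 10 is etherified with 3-chloro-3-methylbut-1-yne (CC(C)(Cl)C#C; K2CO3, KI, CuI cat., acetone, reflux) to the propargyl ether F3. Semihydrogenation (H2, Pd/CaCO3 poisoned with Pb(OAc)2, quinoline, EtOAc) gives the 1,1-dimethylallyl ether F4. Heating (N,N-diethylaniline, about 130 °C) then triggers an aromatic Claisen rearrangement; the [3,3] shift goes to C3, the ortho position joined to C4 by the bond of higher double-bond character in the chelated ring, and the allyl transposition turns the reverse-prenyl ether into the normal C-prenyl group of 11.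

Third, step 12. Cleavage of six ethers on the most valuable compound may stall, liberated resorcinol phenoxides may be C-allylated by the π-allylpalladium intermediate, and the free polyphenol may oxidise in air during the long exposure. The fallback sets out from 14 and 9 and comes back at 18. The allyl groups are removed at the fragment stage as in the first fallback, to morachalcone A F1 and triol diene F2, where by-products are easy to separate. Both are re-protected as acetates (Ac2O, pyridine, 0 °C; the ketone-chelated 2'-OH of F1 is spared), giving chalcone triacetate F5 and diene triacetate F6. The same borate-promoted cycloaddition as in step 11 (the acetoxy chalcone being the more electrophilic dienophile) gives the hexaacetate adduct F7, and mild methanolysis (K2CO3, MeOH, 0 °C, argon) releases 18 with no palladium at the last stage.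

Further compounds
F1 | step 11 | (E)-1-[2,4-dihydroxy-3-(3-methylbut-2-en-1-yl)phenyl]-3-(2,4-dihydroxyphenyl)prop-2-en-1-one (morachalcone A) | CC(C)=CCc1c(O)ccc(C(=O)/C=C/c2ccc(O)cc2O)c1O
F2 | step 11 | 5-{6-hydroxy-5-[(1E)-3-methylbuta-1,3-dien-1-yl]-1-benzofuran-2-yl}benzene-1,3-diol | C=C(C)/C=C/c1cc2cc(-c3cc(O)cc(O)c3)oc2cc1O
F3 | step 7 | 1-[2-hydroxy-4-(2-methylbut-3-yn-2-yloxy)phenyl]ethanone | CC(=O)c1ccc(OC(C)(C)C#C)cc1O
F4 | step 7 | 1-[2-hydroxy-4-(2-methylbut-3-en-2-yloxy)phenyl]ethanone | CC(=O)c1ccc(OC(C)(C)C=C)cc1O
F5 | step 12 | 4-{(E)-3-[4-acetoxy-2-hydroxy-3-(3-methylbut-2-en-1-yl)phenyl]-3-oxoprop-1-en-1-yl}-1,3-phenylene diacetate | CC(C)=CCc1c(OC(C)=O)ccc(C(=O)/C=C/c2ccc(OC(C)=O)cc2OC(C)=O)c1O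
F6 | step 12 | 5-{6-acetoxy-5-[(1E)-3-methylbuta-1,3-dien-1-yl]-1-benzofuran-2-yl}-1,3-phenylene diacetate | C=C(C)/C=C/c1cc2cc(-c3cc(OC(C)=O)cc(OC(C)=O)c3)oc2cc1OC(C)=O
F7 | step 12 | hexaacetate of 18 (all phenols acetylated except the ketone-chelated 2-OH of ring A), (1R,2R,6S) | CC(C)=CCc1c(OC(C)=O)ccc(C(=O)[C@@H]2[C@@H](c3ccc(OC(C)=O)cc3OC(C)=O)CC(C)=C[C@H]2c2cc3cc(-c4cc(OC(C)=O)cc(OC(C)=O)c4)oc3cc2OC(C)=O)c1O
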